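**Plan**
- Retrosynthetic cuts, in order: the O-protecting groups and the two ring A methyl ethers; the C1–C6 bond of ring A (aldol aromatisation); the depside C(=O)–O bond (acylketene plus ring B phenol); the chain C4–C5 bond (dioxinone γ-acylation) and the C4–CH2O bond (γ-hydroxymethylation).
- Enabling feature: ring A has oxygen on C2 and C4, methyl on C6, the ester carbon on C1 and the CH2O group on C3. This is the pattern of a 3,5,7-trioxooctanoate folded C2 to C7 with the CH2O group on chain C4.
- Forward: the ring B phenol is made from methyl atrarate (steps 1–4) and the C8 chain is built on a dioxinone (steps 5–9). Thermolysis joins the two through the ester (step 10), and ring A, the only ring formed, then closes (step 11).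
- Endgame: O-methylation, hydrogenolysis, desilylation (steps 12–14). Ring B carries benzyl groups; the CH2O group carries a tert-butyldiphenylsilyl group, chosen for its acid stability.
- Stereochemistry: the target is achiral; the single racemic, enolisable centre of the chain (C4) becomes an aromatic carbon.

Key step: step 11

Assumption: salts formed in situ (lithium dienolates, phenoxides, the chelated Weinreb adduct) count as ionised forms of the numbered compounds; only neutral transient species are numbered as intermediates.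

**Route**

Step 1
Reactants: 1 methyl 2,4-dihydroxy-3,6-dimethylbenzoate (atraric acid)
Product: 2 methyl 4-(allyloxy)-2-hydroxy-3,6-dimethylbenzoate
Conditions: allyl bromide (1.1 equiv), K2CO3, acetone, reflux
Reagents that add atoms: allyl bromide, C=CCBr
Why: Williamson etherification in which the 2-hydroxyl, hydrogen-bonded to the ester carbonyl, stays unreactive under K2CO3 in acetone, so only the 4-hydroxyl is alkylated.

Step 2
Reactants: 2 methyl 4-(allyloxy)-2-hydroxy-3,6-dimethylbenzoate
Product: 3 4-(allyloxy)-2-hydroxy-3,6-dimethylbenzoic acid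
Conditions: KOH, EtOH/H2O, reflux; then 1 M HCl, 0 °C
Reagents that add atoms: potassium hydroxide, [K+].[OH-]
Why: Saponification of a salicylate-type ester that still has a free ortho-hydroxyl should proceed in hot aqueous ethanolic KOH without touching the allyl ether, and cold acidification avoids decarboxylation of the electron-rich acid.

Step 3
Reactants: 3 4-(allyloxy)-2-hydroxy-3,6-dimethylbenzoic acid
Product: 4 benzyl 4-(allyloxy)-2-(benzyloxy)-3,6-dimethylbenzoate
Conditions: BnBr (2.5 equiv), K2CO3, DMF, 60 °C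
Reagents that add atoms: benzyl bromide, BrCc1ccccc1
Why: Carboxylate alkylation followed by Williamson etherification, in which the carboxylate reacts first and the chelated 2-hydroxyl follows at 60 °C in DMF, giving ester and ether in one operation.

Step 4
Reactants: 4 benzyl 4-(allyloxy)-2-(benzyloxy)-3,6-dimethylbenzoate
Product: 5 benzyl 2-(benzyloxy)-4-hydroxy-3,6-dimethylbenzoate (ring B phenol)
Conditions: Pd(PPh3)4 (5 mol %), morpholine, THF, rt
Reagents that add atoms: none
Why: Tsuji–Trost deallylation in which zerovalent palladium ionises the aryl allyl ether to a π-allyl complex that morpholine intercepts, leaving the benzyl ether and the hindered benzyl ester untouched.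

Step 5
Reactants: 6 ethyl 2-(2-methyl-1,3-dioxolan-2-yl)acetate
Product: 7 N-methoxy-N-methyl-2-(2-methyl-1,3-dioxolan-2-yl)acetamide
Conditions: MeNH(OMe)·HCl, i-PrMgCl, THF, −20 to 0 °C
Reagents that add atoms: N,O-dimethylhydroxylamine hydrochloride, CNOC.Cl
Why: Weinreb amide formation by aminolysis of the ester with the chloromagnesium amide of N,O-dimethylhydroxylamine, conditions to which the dioxolane is inert.

Step 6
Reactants: 8 2,2,6-trimethyl-4H-1,3-dioxin-4-one; 9 formaldehyde (monomer, from cracked paraformaldehyde)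
Product: 10 6-(2-hydroxyethyl)-2,2-dimethyl-4H-1,3-dioxin-4-one
Conditions: LiN(i-Pr)2, THF, −78 °C; CH2O (g), −78 °C; aq. NH4Cl
Reagents that add atoms: none
Why: Vinylogous aldol addition, since the lithium dienolate of the dioxinone reacts with aldehydes at the exocyclic γ-carbon; no stereocentre is formed.

Step 7
Reactants: 10 6-(2-hydroxyethyl)-2,2-dimethyl-4H-1,3-dioxin-4-one
Product: 11 6-[2-(tert-butyldiphenylsilyloxy)ethyl]-2,2-dimethyl-4H-1,3-dioxin-4-one
Conditions: TBDPSCl, imidazole, CH2Cl2, 0 °C to rt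
Reagents that add atoms: tert-butyl(chloro)diphenylsilane, CC(C)(C)[Si](Cl)(c1ccccc1)c1ccccc1
Why: Standard silylation of a primary alcohol; the tert-butyldiphenylsilyl ether is preferred to the dimethyl analogue because it must survive the acidic ketal cleavage of step 9 and resist migration to a neighbouring phenoxide in step 12.

Step 8
Reactants: 11 6-[2-(tert-butyldiphenylsilyloxy)ethyl]-2,2-dimethyl-4H-1,3-dioxin-4-one; 7 N-methoxy-N-methyl-2-(2-methyl-1,3-dioxolan-2-yl)acetamide
Product: 12 6-[1-(tert-butyldiphenylsilyloxy)-4-(2-methyl-1,3-dioxolan-2-yl)-3-oxobutan-2-yl]-2,2-dimethyl-4H-1,3-dioxin-4-one (racemic)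
Conditions: LiN(i-Pr)2 (1.1 equiv), THF, −78 °C; then 7, −78 to −30 °C; aq. NH4Cl
Reagents that add atoms: none
Why: Crossed Claisen-type γ-acylation of the dioxinone dienolate by a Weinreb amide, whose chelated tetrahedral adduct persists until quench so that neither over-addition nor proton transfer consumes dienolate, while the low temperature keeps β-elimination of silyloxide slow; the new C4 centre is racemic and enolisable, which is of no consequence.

Step 9
Reactants: 12 6-[1-(tert-butyldiphenylsilyloxy)-4-(2-methyl-1,3-dioxolan-2-yl)-3-oxobutan-2-yl]-2,2-dimethyl-4H-1,3-dioxin-4-one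
Product: 13 6-[1-(tert-butyldiphenylsilyloxy)-3,5-dioxohexan-2-yl]-2,2-dimethyl-4H-1,3-dioxin-4-one (racemic diketo-dioxinone)
Conditions: 1 M HCl, THF, rt
Reagents that add atoms: water, O
Why: Acid-catalysed ketal hydrolysis, which the dioxinone (a ring that is itself assembled under acid) and the primary tert-butyldiphenylsilyl ether should tolerate in dilute HCl at room temperature.

Step 10
Reactants: 13 6-[1-(tert-butyldiphenylsilyloxy)-3,5-dioxohexan-2-yl]-2,2-dimethyl-4H-1,3-dioxin-4-one; 5 benzyl 2-(benzyloxy)-4-hydroxy-3,6-dimethylbenzoate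
Product: 15 3-(benzyloxy)-4-[(benzyloxy)carbonyl]-2,5-dimethylphenyl 4-[(tert-butyldiphenylsilyloxy)methyl]-3,5,7-trioxooctanoate (racemic), via acylketene 14 (not isolated)
Conditions: 5 (1.1 equiv), PhMe, 110 °C
Reagents that add atoms: none
Why: Retro-hetero-Diels–Alder fragmentation of the dioxinone releases acetone and acylketene 14, which the free 4-hydroxyl of 5 captures at the unhindered ketene carbon (ketene acylation), so the ester that would be hard to form from a di-ortho-substituted benzoic acid is in place before ring A exists.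

Step 11
Reactants: 15 3-(benzyloxy)-4-[(benzyloxy)carbonyl]-2,5-dimethylphenyl 4-[(tert-butyldiphenylsilyloxy)methyl]-3,5,7-trioxooctanoate
Product: 17 3-(benzyloxy)-4-[(benzyloxy)carbonyl]-2,5-dimethylphenyl 3-[(tert-butyldiphenylsilyloxy)methyl]-2,4-dihydroxy-6-methylbenzoate, via cyclic aldol 16 (not isolated)
Conditions: Et3N (0.3 equiv), CH2Cl2, 0 °C to rt; then AcOH (0.5 equiv), rt
Reagents that add atoms: none
Why: Triethylamine generates the enolate of the C2–C3 β-keto ester, whose C2 adds to the C7 methyl ketone (intramolecular aldol) to give cyclic aldol 16; loss of water and enolisation of the C3 and C5 carbonyls then deliver the resorcylate, and the aromatic stabilisation makes the sequence irreversible. The closest known reaction type is the biomimetic aromatisation of 3,5,7-triketo esters obtained by acylketene capture. Ring A closes in a 6-(enolendo)-exo-trig mode, forming the C1–C6 bond of the arene. No stereocentre remains, since the racemic C4 centre of 15 and the carbinol and methine centres of 16 all become sp2 carbons. The step needs the C2-to-C7 aldol to outrun Claisen closure of C6 onto C1, lactonisation of the C5 enol oxygen onto the aryl ester, aldol attack of the C8 methyl on C3 and β-loss of silanol from C4. The doubly activated C2, the absence of alkoxide or hydroxide, the sub-stoichiometric weak base at or below room temperature and the poor leaving ability of silyloxide from a stabilised diketone enolate should secure this.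

Step 12
Reactants: 17 3-(benzyloxy)-4-[(benzyloxy)carbonyl]-2,5-dimethylphenyl 3-[(tert-butyldiphenylsilyloxy)methyl]-2,4-dihydroxy-6-methylbenzoate
Product: 18 3-(benzyloxy)-4-[(benzyloxy)carbonyl]-2,5-dimethylphenyl 3-[(tert-butyldiphenylsilyloxy)methyl]-2,4-dimethoxy-6-methylbenzoate
Conditions: MeI (excess), K2CO3, DMF, rt to 40 °C
Reagents that add atoms: iodomethane, CI
Why: Williamson O-methylation of both ring A phenols, the chelated 2-hydroxyl included; ring B has no free hydroxyl, and the hindered depside ester, the benzyl ester and the bulky silyl ether should be stable to carbonate.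

Step 13
Reactants: 18 3-(benzyloxy)-4-[(benzyloxy)carbonyl]-2,5-dimethylphenyl 3-[(tert-butyldiphenylsilyloxy)methyl]-2,4-dimethoxy-6-methylbenzoate
Product: 19 4-({3-[(tert-butyldiphenylsilyloxy)methyl]-2,4-dimethoxy-6-methylbenzoyl}oxy)-2-hydroxy-3,6-dimethylbenzoic acid
Conditions: H2 (1 atm), Pd/C (palladium on carbon), EtOAc, rt
Reagents that add atoms: none
Why: Hydrogenolysis of the benzyl ether and the benzyl ester in neutral ethyl acetate, with the silyl group kept on so that the hindered benzylic C–O bond of ring A is not over-reduced to a methyl group.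

Step 14
Reactants: 19 4-({3-[(tert-butyldiphenylsilyloxy)methyl]-2,4-dimethoxy-6-methylbenzoyl}oxy)-2-hydroxy-3,6-dimethylbenzoic acid
Product: 20 4-{[3-(hydroxymethyl)-2,4-dimethoxy-6-methylbenzoyl]oxy}-2-hydroxy-3,6-dimethylbenzoic acid (target)
Conditions: HF·pyridine, pyridine, THF, 0 °C to rt
Reagents that add atoms: none
Why: Fluoride-mediated desilylation under pyridine-buffered conditions, mild enough for the depside ester and for the electron-rich, acid-sensitive 2,6-dimethoxybenzyl alcohol that is released.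

**Compound list**

1 | methyl 2,4-dihydroxy-3,6-dimethylbenzoate (atraric acid) | COC(=O)c1c(C)cc(O)c(C)c1O | starting material
2 | methyl 4-(allyloxy)-2-hydroxy-3,6-dimethylbenzoate | COC(=O)c1c(C)cc(OCC=C)c(C)c1O | intermediate
3 | 4-(allyloxy)-2-hydroxy-3,6-dimethylbenzoic acid | OC(=O)c1c(C)cc(OCC=C)c(C)c1O | intermediate
4 | benzyl 4-(allyloxy)-2-(benzyloxy)-3,6-dimethylbenzoate | C=CCOc1cc(C)c(C(=O)OCc2ccccc2)c(OCc2ccccc2)c1C | intermediate
5 | benzyl 2-(benzyloxy)-4-hydroxy-3,6-dimethylbenzoate | Cc1cc(O)c(C)c(OCc2ccccc2)c1C(=O)OCc1ccccc1 | intermediate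
6 | ethyl 2-(2-methyl-1,3-dioxolan-2-yl)acetate | CCOC(=O)CC1(C)OCCO1 | starting material
7 | N-methoxy-N-methyl-2-(2-methyl-1,3-dioxolan-2-yl)acetamide | CON(C)C(=O)CC1(C)OCCO1 | intermediate
8 | 2,2,6-trimethyl-4H-1,3-dioxin-4-one | CC1=CC(=O)OC(C)(C)O1 | starting material
9 | formaldehyde | C=O | starting material
10 | 6-(2-hydroxyethyl)-2,2-dimethyl-4H-1,3-dioxin-4-one | CC1(C)OC(CCO)=CC(=O)O1 | intermediate
11 | 6-[2-(tert-butyldiphenylsilyloxy)ethyl]-2,2-dimethyl-4H-1,3-dioxin-4-one | CC1(C)OC(CCO[Si](c2ccccc2)(c2ccccc2)C(C)(C)C)=CC(=O)O1 | intermediate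
12 | 6-[1-(tert-butyldiphenylsilyloxy)-4-(2-methyl-1,3-dioxolan-2-yl)-3-oxobutan-2-yl]-2,2-dimethyl-4H-1,3-dioxin-4-one (racemic) | CC1(CC(=O)C(CO[Si](c2ccccc2)(c2ccccc2)C(C)(C)C)C2=CC(=O)OC(C)(C)O2)OCCO1 | intermediate
13 | 6-[1-(tert-butyldiphenylsilyloxy)-3,5-dioxohexan-2-yl]-2,2-dimethyl-4H-1,3-dioxin-4-one (racemic) | CC(=O)CC(=O)C(CO[Si](c1ccccc1)(c1ccccc1)C(C)(C)C)C1=CC(=O)OC(C)(C)O1 | intermediate
14 | acylketene 4-[(tert-butyldiphenylsilyloxy)methyl]-3,5,7-trioxooct-1-en-1-one (not isolated) | CC(=O)CC(=O)C(CO[Si](c1ccccc1)(c1ccccc1)C(C)(C)C)C(=O)C=C=O | intermediate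
15 | 3-(benzyloxy)-4-[(benzyloxy)carbonyl]-2,5-dimethylphenyl 4-[(tert-butyldiphenylsilyloxy)methyl]-3,5,7-trioxooctanoate (racemic) | CC(=O)CC(=O)C(CO[Si](c1ccccc1)(c1ccccc1)C(C)(C)C)C(=O)CC(=O)Oc1cc(C)c(C(=O)OCc2ccccc2)c(OCc2ccccc2)c1C | intermediate
16 | cyclic aldol 3-(benzyloxy)-4-[(benzyloxy)carbonyl]-2,5-dimethylphenyl 3-[(tert-butyldiphenylsilyloxy)methyl]-6-hydroxy-6-methyl-2,4-dioxocyclohexane-1-carboxylate (diastereomer mixture, not isolated) | CC1(O)CC(=O)C(CO[Si](c2ccccc2)(c2ccccc2)C(C)(C)C)C(=O)C1C(=O)Oc1cc(C)c(C(=O)OCc2ccccc2)c(OCc2ccccc2)c1C | intermediate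
17 | 3-(benzyloxy)-4-[(benzyloxy)carbonyl]-2,5-dimethylphenyl 3-[(tert-butyldiphenylsilyloxy)methyl]-2,4-dihydroxy-6-methylbenzoate | Cc1cc(O)c(CO[Si](c2ccccc2)(c2ccccc2)C(C)(C)C)c(O)c1C(=O)Oc1cc(C)c(C(=O)OCc2ccccc2)c(OCc2ccccc2)c1C | intermediate
18 | 3-(benzyloxy)-4-[(benzyloxy)carbonyl]-2,5-dimethylphenyl 3-[(tert-butyldiphenylsilyloxy)methyl]-2,4-dimethoxy-6-methylbenzoate | COc1cc(C)c(C(=O)Oc2cc(C)c(C(=O)OCc3ccccc3)c(OCc3ccccc3)c2C)c(OC)c1CO[Si](c1ccccc1)(c1ccccc1)C(C)(C)C | intermediate
19 | 4-({3-[(tert-butyldiphenylsilyloxy)methyl]-2,4-dimethoxy-6-methylbenzoyl}oxy)-2-hydroxy-3,6-dimethylbenzoic acid | COc1cc(C)c(C(=O)Oc2cc(C)c(C(=O)O)c(O)c2C)c(OC)c1CO[Si](c1ccccc1)(c1ccccc1)C(C)(C)C | intermediate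
20 | 4-{[3-(hydroxymethyl)-2,4-dimethoxy-6-methylbenzoyl]oxy}-2-hydroxy-3,6-dimethylbenzoic acid | COc1cc(C)c(C(=O)Oc2cc(C)c(C(=O)O)c(O)c2C)c(OC)c1CO | target

**Step count and risks**

Total steps: 14. Longest linear sequence: 9 steps (steps 6–14 from dioxinone 8; equally steps 1–4 and 10–14 from 1).

Steps most likely to fail:

1. Step 11 (key step). The aldol closure may be outrun by lactonisation of the C5 enol oxygen onto the activated aryl ester with loss of the ring B phenol, by Claisen closure of C6 onto C1, by reversion to the acylketene, or by β-elimination of silanol from C4. Fallback: close ring A before the ester exists. Setting out from 13, Et3N in CH2Cl2 should drive the same C2-to-C7 aldol on the dioxinone itself, through the bicyclic aldol F1 (not isolated), to the isopropylidene-protected resorcylate 7-hydroxy-8-[(tert-butyldiphenylsilyloxy)methyl]-2,2,5-trimethyl-4H-1,3-benzodioxin-4-one F2. MeI and K2CO3 would give the 7-methyl ether F3. Irradiation at 300 nm in CH2Cl2 with phenol 5 would expel acetone and release the quinoketene F4 (not isolated), whose capture by 5 gives the mono-methylated depside F5 with a free ring A 2-hydroxyl. Methylation of F5 (MeI, K2CO3, DMF) comes back to the route at 18.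

2. Step 10. The acylketene may be consumed by attack of its own C5 enol oxygen (pyranone formation) or by dimerisation faster than the ortho-methylated phenol adds. Fallback: a classical depside union. Setting out from 13, thermolysis in toluene with excess allyl alcohol should pass through acylketene 14 to the allyl triketo ester F6. Et3N then closes ring A through the cyclic aldol F7 (not isolated) to the allyl resorcylate F8. MeI and K2CO3 give the dimethyl ether F9, and Pd(PPh3)4 with morpholine frees the benzoic acid F10. Trifluoroacetic anhydride in toluene converts F10 into the mixed anhydride F11 (not isolated), which acylates phenol 5 and so comes back to the route at 18.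

3. Step 8. Acylation of the hindered, γ-substituted dienolate may be slow enough that warming triggers β-elimination of silyloxide or attack through the α-carbon. Fallback: aldol addition and oxidation in place of acylation. Ester 6 is reduced with i-Bu2AlH (CH2Cl2, −78 °C) to the aldehyde 2-(2-methyl-1,3-dioxolan-2-yl)acetaldehyde F12. Setting out from 11, its lithium dienolate (LiN(i-Pr)2, THF, −78 °C) adds to F12 at −78 °C to give the γ-aldol adduct F13 as a diastereomer mixture. Dess–Martin periodinane (CH2Cl2, NaHCO3) oxidises F13 to 12, where the route resumes.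

**Further compounds**

F1 | step 11 | 8-[(tert-butyldiphenylsilyloxy)methyl]-5-hydroxy-2,2,5-trimethyl-5,6-dihydro-4H-1,3-benzodioxine-4,7(8H)-dione (bicyclic aldol, not isolated) | CC1(O)CC(=O)C(CO[Si](c2ccccc2)(c2ccccc2)C(C)(C)C)C2=C1C(=O)OC(C)(C)O2
F2 | step 11 | 7-hydroxy-8-[(tert-butyldiphenylsilyloxy)methyl]-2,2,5-trimethyl-4H-1,3-benzodioxin-4-one | Cc1cc(O)c(CO[Si](c2ccccc2)(c2ccccc2)C(C)(C)C)c2OC(C)(C)OC(=O)c12
F3 | step 11 | 8-[(tert-butyldiphenylsilyloxy)methyl]-7-methoxy-2,2,5-trimethyl-4H-1,3-benzodioxin-4-one | COc1cc(C)c2C(=O)OC(C)(C)Oc2c1CO[Si](c1ccccc1)(c1ccccc1)C(C)(C)C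
F4 | step 11 | quinoketene 2-[(tert-butyldiphenylsilyloxy)methyl]-3-methoxy-5-methyl-6-(oxomethylidene)cyclohexa-2,4-dien-1-one (not isolated) | CC1=CC(OC)=C(CO[Si](c2ccccc2)(c2ccccc2)C(C)(C)C)C(=O)C1=C=O
F5 | step 11 | 3-(benzyloxy)-4-[(benzyloxy)carbonyl]-2,5-dimethylphenyl 3-[(tert-butyldiphenylsilyloxy)methyl]-2-hydroxy-4-methoxy-6-methylbenzoate | COc1cc(C)c(C(=O)Oc2cc(C)c(C(=O)OCc3ccccc3)c(OCc3ccccc3)c2C)c(O)c1CO[Si](c1ccccc1)(c1ccccc1)C(C)(C)C
F6 | step 10 | allyl 4-[(tert-butyldiphenylsilyloxy)methyl]-3,5,7-trioxooctanoate | CC(=O)CC(=O)C(CO[Si](c1ccccc1)(c1ccccc1)C(C)(C)C)C(=O)CC(=O)OCC=C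
F7 | step 10 | allyl 3-[(tert-butyldiphenylsilyloxy)methyl]-6-hydroxy-6-methyl-2,4-dioxocyclohexane-1-carboxylate (cyclic aldol, not isolated) | CC1(O)CC(=O)C(CO[Si](c2ccccc2)(c2ccccc2)C(C)(C)C)C(=O)C1C(=O)OCC=C
F8 | step 10 | allyl 3-[(tert-butyldiphenylsilyloxy)methyl]-2,4-dihydroxy-6-methylbenzoate | Cc1cc(O)c(CO[Si](c2ccccc2)(c2ccccc2)C(C)(C)C)c(O)c1C(=O)OCC=C
F9 | step 10 | allyl 3-[(tert-butyldiphenylsilyloxy)methyl]-2,4-dimethoxy-6-methylbenzoate | COc1cc(C)c(C(=O)OCC=C)c(OC)c1CO[Si](c1ccccc1)(c1ccccc1)C(C)(C)C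
F10 | step 10 | 3-[(tert-butyldiphenylsilyloxy)methyl]-2,4-dimethoxy-6-methylbenzoic acid | COc1cc(C)c(C(=O)O)c(OC)c1CO[Si](c1ccccc1)(c1ccccc1)C(C)(C)C
F11 | step 10 | 3-[(tert-butyldiphenylsilyloxy)methyl]-2,4-dimethoxy-6-methylbenzoic trifluoroacetic anhydride (not isolated) | COc1cc(C)c(C(=O)OC(=O)C(F)(F)F)c(OC)c1CO[Si](c1ccccc1)(c1ccccc1)C(C)(C)C
F12 | step 8 | 2-(2-methyl-1,3-dioxolan-2-yl)acetaldehyde | CC1(CC=O)OCCO1
F13 | step 8 | 6-[1-(tert-butyldiphenylsilyloxy)-3-hydroxy-4-(2-methyl-1,3-dioxolan-2-yl)butan-2-yl]-2,2-dimethyl-4H-1,3-dioxin-4-one | CC1(CC(O)C(CO[Si](c2ccccc2)(c2ccccc2)C(C)(C)C)C2=CC(=O)OC(C)(C)O2)OCCO1
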